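**Plan**

- Atom numbering is that of the cyclopenta[c]pyran core of the target (C1, O2, C3, C4, C4a, C5, C6, C7, C7a). The retrosynthesis cuts, in order: the O–CH3 bond; the bond from C1 to C3 of the chromone; the O2–C1 hemiacetal bond (back to a 1,5-dicarbonyl compound); the C3–acyl bond; the ring bond C4a–C5; the C4=C4a olefin and the C7a–C1 bond.
- Forward: (S)-citronellal is hydroxymethylated at C7a and closed by Z-olefination to a 3-methyl-5,6-dihydropyran-2-one, which already holds O2, C1, C7a, C4a, C4 and C3 of the final pyran. The side-chain alkene is cut down to a carboxylic acid that serves as a handle on C5.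
- Key event: C4a is the β-carbon of the unsaturated lactone unit C3(=O)–C4(CH3)=C4a, and C5 ends the three-carbon tether C7–C6–C5 on the neighbouring ring carbon C7a. A C5 radical made by decarboxylation therefore closes the cyclopentane 5-exo and cis.
- The lactone is then opened at C3 by an isovaleryl anion equivalent, C1 is oxidized, and unmasking the 1,2-diketone re-closes the pyran as its enol-ether lactol. 4-Hydroxy-5-methylcoumarin is joined at C1 and methylated on the 2-oxygen.
- Stereochemistry: C7 from (S)-citronellal; C7a from the organocatalyst; C4a from C7a through the cis ring closure; C1 from convex-face, reversible addition to the cyclic oxocarbenium ion.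

Key step: step 4

Remark: from step 4 to step 8 the methyl-bearing C4 is carried as a mixture of epimers; it becomes sp2 when the pyran re-closes in step 8, so the mixture converges.

**Step 1**
Reactants: 1 (S)-citronellal; 2 formaldehyde
Product: 3 (2S,3S)-2-(hydroxymethyl)-3,7-dimethyloct-6-enal
Conditions: (R)-2-[diphenyl(trimethylsilyloxy)methyl]pyrrolidine (20 mol%), 37% aq. HCHO, pH 7 phosphate buffer, toluene, rt; used crude at once
Reagents that add atoms: none
Why: Enamine-mediated cross-aldol with formaldehyde (organocatalytic α-hydroxymethylation), in which the E-enamine of 1 is attacked on the face remote from the CPh2(OSiMe3) group, so the (R)-catalyst should set C7a as (S) under catalyst control while the C7 centre is a spectator.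

**Step 2**
Reactants: 3 (2S,3S)-2-(hydroxymethyl)-3,7-dimethyloct-6-enal; 4 ethyl 2-[bis(2,2,2-trifluoroethoxy)phosphoryl]propanoate
Product: 6 (5R)-3-methyl-5-[(2S)-6-methylhept-5-en-2-yl]-5,6-dihydro-2H-pyran-2-one, via Z-hydroxy enoate 5 (not isolated)
Conditions: 4, KN(SiMe3)2, 18-crown-6, THF, −78 °C; then 3, −78 °C; work-up; then p-TsOH·H2O (cat.), CH2Cl2, rt
Reagents that add atoms: none
Why: Still–Gennari variant of the Horner–Wadsworth–Emmons olefination, in which the electron-poor phosphonate should give the Z-trisubstituted enoate under kinetic control, and only this isomer can lactonize with the C1 hydroxyl, so acid closes the dihydropyranone without touching C7a.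

**Step 3**
Reactants: 6 (5R)-3-methyl-5-[(2S)-6-methylhept-5-en-2-yl]-5,6-dihydro-2H-pyran-2-one
Product: 8 (4S)-4-[(3R)-5-methyl-6-oxo-3,6-dihydro-2H-pyran-3-yl]pentanoic acid, via aldehyde 7 (not isolated)
Conditions: O3, CH2Cl2, −78 °C (Sudan Red 7B end point); Me2S, −78 °C → rt; then NaClO2, NaH2PO4, 2-methylbut-2-ene, t-BuOH/H2O, rt
Reagents that add atoms: ozone [O-][O+]=O; sodium chlorite [Na+].[O-]Cl=O
Why: Ozonolysis followed by Pinnick oxidation, in which ozone should attack the electron-rich trisubstituted side-chain alkene much faster than the electron-poor conjugated lactone alkene and chlorite oxidizes only the aldehyde, leaving both stereocentres and the enoate intact.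

**Step 4**
Reactants: 8 (4S)-4-[(3R)-5-methyl-6-oxo-3,6-dihydro-2H-pyran-3-yl]pentanoic acid
Product: 10 (4aS,7S,7aR)-4,7-dimethylhexahydrocyclopenta[c]pyran-3(1H)-one (C4 epimers), via N-acyloxyphthalimide 9 (not isolated)
Conditions: N-hydroxyphthalimide, N,N'-diisopropylcarbodiimide, DMAP (cat.), CH2Cl2, rt; filter; then Ru(bpy)3(PF6)2 (1 mol%), Hantzsch ester (1.5 equiv), i-Pr2NEt·HBF4, CH2Cl2 (0.02 M), blue LEDs, rt
Reagents that add atoms: none
Why: The photoexcited Ru(bpy)3(PF6)2, reductively quenched by the Hantzsch ester, transfers an electron to the N-acyloxyphthalimide 9, which loses phthalimide anion and CO2 to give the primary C5 radical; this adds to C4a, the β-carbon of the α-methyl-α,β-unsaturated δ-lactone, and the tertiary α-acyl radical at C4 is then quenched by hydrogen-atom transfer from the Hantzsch ester. The closest known reaction type is the reductive decarboxylative Giese addition of redox-active esters to acrylates and enones, run here intramolecularly. The cyclopentane closes in the 5-exo-trig mode (C4a inside, C4 outside the new ring), the 6-endo alternative at the methyl-bearing C4 being slower on steric and polar grounds. C4a is set by C7a, because the three-carbon tether on C7a can reach only the same face of the neighbouring ring carbon, so the ring fusion must be cis (4aS with 7aR); C4 forms as an epimer mixture that is of no consequence. The step needs cyclization to outrun direct hydrogen capture by the C5 radical and 1,5-hydrogen shift from C1, and the polarity match between the nucleophilic alkyl radical and the electron-poor alkene, the short tether and the high dilution should secure this.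

**Step 5**
Reactants: 11 3-methylbutanal; 12 propane-1,3-dithiol
Product: 13 2-(2-methylpropyl)-1,3-dithiane
Conditions: BF3·OEt2 (cat.), CH2Cl2, 0 °C → rt
Reagents that add atoms: none
Why: Lewis-acid catalysed dithioacetalization of an aldehyde, which provides the acyl anion equivalent for the isovaleryl group.

**Step 6**
Reactants: 10 (4aS,7S,7aR)-4,7-dimethylhexahydrocyclopenta[c]pyran-3(1H)-one (C4 epimers); 13 2-(2-methylpropyl)-1,3-dithiane
Product: 14 2-[(1S,2R,3S)-2-(hydroxymethyl)-3-methylcyclopentyl]-1-[2-(2-methylpropyl)-1,3-dithian-2-yl]propan-1-one (in equilibrium with its cyclic hemiketal)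
Conditions: 13, n-BuLi, THF, −30 °C; then 10, −78 → −20 °C; sat. aq. NH4Cl
Reagents that add atoms: none
Why: Corey–Seebach umpolung, in which the lithiated dithiane adds once to the lactone carbonyl C3 and the tetrahedral lithium alkoxide, flanked by a quaternary and a tertiary carbon, should resist a second addition, so work-up frees the C1 hydroxyl and the C3 ketone with the ring stereocentres untouched.

**Step 7**
Reactants: 14 2-[(1S,2R,3S)-2-(hydroxymethyl)-3-methylcyclopentyl]-1-[2-(2-methylpropyl)-1,3-dithian-2-yl]propan-1-one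
Product: 15 (1R,2S,5S)-2-methyl-5-{1-[2-(2-methylpropyl)-1,3-dithian-2-yl]-1-oxopropan-2-yl}cyclopentane-1-carbaldehyde
Conditions: Dess–Martin periodinane, CH2Cl2, 0 °C → rt
Reagents that add atoms: none
Why: Dess–Martin oxidation of the primary alcohol (the open form of the hydroxy ketone/hemiketal equilibrium) to the aldehyde under non-basic conditions, which should spare the epimerizable C7a centre and the dithiane.

**Step 8**
Reactants: 15 (1R,2S,5S)-2-methyl-5-{1-[2-(2-methylpropyl)-1,3-dithian-2-yl]-1-oxopropan-2-yl}cyclopentane-1-carbaldehyde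
Product: 17 1-[(4aS,7S,7aR)-1-hydroxy-4,7-dimethyl-1,4a,5,6,7,7a-hexahydrocyclopenta[c]pyran-3-yl]-3-methylbutan-1-one (C1 anomers), via diketo aldehyde 16 (not isolated)
Conditions: PhI(OCOCF3)2, MeCN/H2O, 0 °C; used crude
Reagents that add atoms: water O
Why: Oxidative dithiane hydrolysis with a hypervalent iodine reagent unmasks the 1,2-diketone, whose C3 enol (towards C4) adds to the C1 aldehyde to close the six-membered enol-ether hemiacetal as a 1,5-dicarbonyl compound does, which erases the C4 epimer mixture, while cold and short exposure should keep aldol pathways and C7a epimerization from competing.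

**Step 9**
Reactants: 18 1-(2-hydroxy-6-methylphenyl)ethan-1-one; 19 diethyl carbonate
Product: 20 4-hydroxy-5-methyl-2H-chromen-2-one
Conditions: NaH, toluene, 110 °C; then aq. HCl
Reagents that add atoms: none
Why: Claisen-type C-acylation of the ketone enolate with diethyl carbonate followed by lactonization onto the phenol, the standard route from an o-hydroxyacetophenone to a 4-hydroxycoumarin.

**Step 10**
Reactants: 17 1-[(4aS,7S,7aR)-1-hydroxy-4,7-dimethyl-1,4a,5,6,7,7a-hexahydrocyclopenta[c]pyran-3-yl]-3-methylbutan-1-one; 20 4-hydroxy-5-methyl-2H-chromen-2-one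
Product: 21 4-hydroxy-5-methyl-3-[(1R,4aS,7S,7aR)-4,7-dimethyl-3-(3-methylbutanoyl)-1,4a,5,6,7,7a-hexahydrocyclopenta[c]pyran-1-yl]-2H-chromen-2-one
Conditions: camphorsulfonic acid (10 mol%), 4 Å molecular sieves, MeCN, rt
Reagents that add atoms: none
Why: Acid-catalysed ionization of the lactol to the cyclic oxocarbenium ion and Friedel–Crafts-type (Knoevenagel-like) C-alkylation by the nucleophilic C3 of the 4-hydroxycoumarin, in which attack on the convex face of the cis-fused bicycle, anti to the cyclopentane ring, and the reversibility of the addition should both favour the (1R) isomer with the aryl group cis to H7a.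

**Step 11**
Reactants: 21 4-hydroxy-5-methyl-3-[(1R,4aS,7S,7aR)-4,7-dimethyl-3-(3-methylbutanoyl)-1,4a,5,6,7,7a-hexahydrocyclopenta[c]pyran-1-yl]-2H-chromen-2-one
Product: 23 2-methoxy-5-methyl-3-[(1R,4aS,7S,7aR)-4,7-dimethyl-3-(3-methylbutanoyl)-1,4a,5,6,7,7a-hexahydrocyclopenta[c]pyran-1-yl]-4H-chromen-4-one, via benzopyrylium triflate 22 (not isolated)
Conditions: MeOTf (1.1 equiv), CH2Cl2, 0 °C → rt; then sat. aq. NaHCO3
Reagents that add atoms: methyl trifluoromethanesulfonate COS(=O)(=O)C(F)(F)F
Why: Alkylation of the neutral 4-hydroxy-2-pyranone tautomer by a hard electrophile occurs at the carbonyl oxygen remote from the mobile proton, giving the 4-hydroxy-2-methoxybenzopyrylium salt, which stays protonated and so safe from a second methylation until bicarbonate removes the 4-OH proton to give the 2-methoxychromone, the peri 5-methyl group further disfavouring reaction at the 4-oxygen.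

**Compound list**

1 | (S)-citronellal, (3S)-3,7-dimethyloct-6-enal | O=CC[C@@H](C)CCC=C(C)C | starting material
2 | formaldehyde | C=O | starting material
3 | (2S,3S)-2-(hydroxymethyl)-3,7-dimethyloct-6-enal | O=C[C@H](CO)[C@@H](C)CCC=C(C)C | intermediate
4 | ethyl 2-[bis(2,2,2-trifluoroethoxy)phosphoryl]propanoate | CCOC(=O)C(C)P(=O)(OCC(F)(F)F)OCC(F)(F)F | starting material
5 | ethyl (2Z,4R,5S)-4-(hydroxymethyl)-2,5,9-trimethyldeca-2,8-dienoate | CCOC(=O)/C(C)=C\[C@H](CO)[C@@H](C)CCC=C(C)C | intermediate
6 | (5R)-3-methyl-5-[(2S)-6-methylhept-5-en-2-yl]-5,6-dihydro-2H-pyran-2-one | C1OC(=O)C(C)=C[C@H]1[C@@H](C)CCC=C(C)C | intermediate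
7 | (4S)-4-[(3R)-5-methyl-6-oxo-3,6-dihydro-2H-pyran-3-yl]pentanal | C1OC(=O)C(C)=C[C@H]1[C@@H](C)CCC=O | intermediate
8 | (4S)-4-[(3R)-5-methyl-6-oxo-3,6-dihydro-2H-pyran-3-yl]pentanoic acid | C1OC(=O)C(C)=C[C@H]1[C@@H](C)CCC(=O)O | intermediate
9 | 1,3-dioxoisoindolin-2-yl (4S)-4-[(3R)-5-methyl-6-oxo-3,6-dihydro-2H-pyran-3-yl]pentanoate | C1OC(=O)C(C)=C[C@H]1[C@@H](C)CCC(=O)ON1C(=O)c2ccccc2C1=O | intermediate
10 | (4aS,7S,7aR)-4,7-dimethylhexahydrocyclopenta[c]pyran-3(1H)-one (C4 epimers) | C1OC(=O)C(C)[C@H]2CC[C@H](C)[C@H]21 | intermediate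
11 | 3-methylbutanal | CC(C)CC=O | starting material
12 | propane-1,3-dithiol | SCCCS | starting material
13 | 2-(2-methylpropyl)-1,3-dithiane | CC(C)CC1SCCCS1 | intermediate
14 | 2-[(1S,2R,3S)-2-(hydroxymethyl)-3-methylcyclopentyl]-1-[2-(2-methylpropyl)-1,3-dithian-2-yl]propan-1-one | OC[C@@H]1[C@@H](C)CC[C@@H]1C(C)C(=O)C2(CC(C)C)SCCCS2 | intermediate
15 | (1R,2S,5S)-2-methyl-5-{1-[2-(2-methylpropyl)-1,3-dithian-2-yl]-1-oxopropan-2-yl}cyclopentane-1-carbaldehyde | O=C[C@@H]1[C@@H](C)CC[C@@H]1C(C)C(=O)C2(CC(C)C)SCCCS2 | intermediate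
16 | (1R,2S,5S)-2-methyl-5-(6-methyl-3,4-dioxoheptan-2-yl)cyclopentane-1-carbaldehyde | O=C[C@@H]1[C@@H](C)CC[C@@H]1C(C)C(=O)C(=O)CC(C)C | intermediate
17 | 1-[(4aS,7S,7aR)-1-hydroxy-4,7-dimethyl-1,4a,5,6,7,7a-hexahydrocyclopenta[c]pyran-3-yl]-3-methylbutan-1-one (C1 anomers) | OC1OC(C(=O)CC(C)C)=C(C)[C@H]2CC[C@H](C)[C@H]21 | intermediate
18 | 1-(2-hydroxy-6-methylphenyl)ethan-1-one | CC(=O)c1c(C)cccc1O | starting material
19 | diethyl carbonate | CCOC(=O)OCC | starting material
20 | 4-hydroxy-5-methyl-2H-chromen-2-one | Cc1cccc2oc(=O)cc(O)c12 | intermediate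
21 | 4-hydroxy-5-methyl-3-[(1R,4aS,7S,7aR)-4,7-dimethyl-3-(3-methylbutanoyl)-1,4a,5,6,7,7a-hexahydrocyclopenta[c]pyran-1-yl]-2H-chromen-2-one | Cc1cccc2oc(=O)c(c(O)c12)[C@@H]1OC(C(=O)CC(C)C)=C(C)[C@H]2CC[C@H](C)[C@H]21 | intermediate
22 | 4-hydroxy-2-methoxy-5-methyl-3-[(1R,4aS,7S,7aR)-4,7-dimethyl-3-(3-methylbutanoyl)-1,4a,5,6,7,7a-hexahydrocyclopenta[c]pyran-1-yl]chromenylium trifluoromethanesulfonate | COc1[o+]c2cccc(C)c2c(O)c1[C@@H]1OC(C(=O)CC(C)C)=C(C)[C@H]2CC[C@H](C)[C@H]21.[O-]S(=O)(=O)C(F)(F)F | intermediate
23 | 2-methoxy-5-methyl-3-[(1R,4aS,7S,7aR)-4,7-dimethyl-3-(3-methylbutanoyl)-1,4a,5,6,7,7a-hexahydrocyclopenta[c]pyran-1-yl]-4H-chromen-4-one | COc1oc2cccc(C)c2c(=O)c1[C@@H]1OC(C(=O)CC(C)C)=C(C)[C@H]2CC[C@H](C)[C@H]21 | target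

**Step count and risks**

Total step count: 11. Longest linear sequence: 9 steps (steps 1, 2, 3, 4, 6, 7, 8, 10, 11).

The three steps most likely to fail:

Step 10. The ring-opened alkylidene form of the adduct may be captured by a second molecule of 20 to give a bis-coumarin, and C7a may epimerize through the open-chain aldehyde under the equilibrating acid. The fallback replaces the thermodynamic condensation by a kinetically controlled Mukaiyama-type coupling of preactivated partners. It sets out from 17 and 20: acetylation of 17 (Ac2O, pyridine) would give the anomeric acetate 1-acetoxy-3-(3-methylbutanoyl)-4,7-dimethyl-1,4a,5,6,7,7a-hexahydrocyclopenta[c]pyran F3, and silylation of 20 (Me3SiCl, Et3N) would give 5-methyl-4-(trimethylsilyloxy)-2H-chromen-2-one F4. Their union with Me3SiOTf (cat.) in CH2Cl2 at −78 °C and aqueous work-up comes back to the route at 21.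

Step 11. Methylation may occur on the 4-oxygen instead of the 2-oxygen, or the acid set free may ionize the C1–O2 bond. The fallback places the methyl group before the fragment union and brings the chromone in as a carbon nucleophile. It sets out from 20 and 15: methylation of 20 with MeOTf would give 2-methoxy-5-methyl-4H-chromen-4-one F5, from which any 4-methoxy isomer is removed at this simple stage, and N-iodosuccinimide would give 3-iodo-2-methoxy-5-methyl-4H-chromen-4-one F6. Nozaki–Hiyama–Kishi addition of F6 to aldehyde 15 (CrCl2, NiCl2 cat., DMF) would give the C1 carbinol with the dithiane still in place F7. Dithiane removal with PhI(OCOCF3)2 would give the diketo carbinol F8, and camphorsulfonic acid would close the pyran by hemiketal formation at C3 and loss of water towards C4. The C1 epimers are expected to converge under the acid by reversible ionization at C1, and the sequence comes back to the route at 23.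

Step 6. Enolization of lactone 10 at C4 by the hindered lithiated dithiane may win over addition to the carbonyl group. The fallback makes the C3–acyl bond by addition to an aldehyde instead of a lactone. It sets out from 10: reduction with i-Bu2AlH (CH2Cl2, −78 °C) would give the lactol (4aS,7S,7aR)-4,7-dimethyloctahydrocyclopenta[c]pyran-3-ol F1, whose open hydroxy aldehyde form should take up lithiated 13 (2.2 equiv, THF, −78 °C) to give the diol 2-[(1S,2R,3S)-2-(hydroxymethyl)-3-methylcyclopentyl]-1-[2-(2-methylpropyl)-1,3-dithian-2-yl]propan-1-ol F2. Oxidation of both hydroxyl groups with Dess–Martin periodinane comes back to the route at 15.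

**Further compounds**

F1 | step 6 | (4aS,7S,7aR)-4,7-dimethyloctahydrocyclopenta[c]pyran-3-ol | C1OC(O)C(C)[C@H]2CC[C@H](C)[C@H]21
F2 | step 6 | 2-[(1S,2R,3S)-2-(hydroxymethyl)-3-methylcyclopentyl]-1-[2-(2-methylpropyl)-1,3-dithian-2-yl]propan-1-ol | OC[C@@H]1[C@@H](C)CC[C@@H]1C(C)C(O)C2(CC(C)C)SCCCS2
F3 | step 10 | (4aS,7S,7aR)-4,7-dimethyl-3-(3-methylbutanoyl)-1,4a,5,6,7,7a-hexahydrocyclopenta[c]pyran-1-yl acetate | CC(=O)OC1OC(C(=O)CC(C)C)=C(C)[C@H]2CC[C@H](C)[C@H]21
F4 | step 10 | 5-methyl-4-(trimethylsilyloxy)-2H-chromen-2-one | Cc1cccc2oc(=O)cc(O[Si](C)(C)C)c12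
F5 | step 11 | 2-methoxy-5-methyl-4H-chromen-4-one | COc1cc(=O)c2c(C)cccc2o1
F6 | step 11 | 3-iodo-2-methoxy-5-methyl-4H-chromen-4-one | COc1oc2cccc(C)c2c(=O)c1I
F7 | step 11 | 3-{hydroxy[(1R,2S,5S)-2-methyl-5-{1-[2-(2-methylpropyl)-1,3-dithian-2-yl]-1-oxopropan-2-yl}cyclopentyl]methyl}-2-methoxy-5-methyl-4H-chromen-4-one | COc1oc2cccc(C)c2c(=O)c1C(O)[C@@H]1[C@@H](C)CC[C@@H]1C(C)C(=O)C2(CC(C)C)SCCCS2
F8 | step 11 | 3-{hydroxy[(1R,2S,5S)-2-methyl-5-(6-methyl-3,4-dioxoheptan-2-yl)cyclopentyl]methyl}-2-methoxy-5-methyl-4H-chromen-4-one | COc1oc2cccc(C)c2c(=O)c1C(O)[C@@H]1[C@@H](C)CC[C@@H]1C(C)C(=O)C(=O)CC(C)C
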